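**Plan**
1. Retrosynthetic cuts, in order: the C12 propionate and C2/C9 acetates; C3=C4 (ring-closing metathesis, ten-membered ring last); C8–C17 with the γ-lactone (intramolecular Reformatsky); C6–C7 (γ-chloroallylation); C8–C9 (glycolate aldol).
2. Core cut: C11–C12 of the cyclohexene by a ring-contracting Ireland–Claisen rearrangement; behind it C14–C13 (alkoxyacetylide), C1–C2 (acrolein aldol) and C10–C9 (asymmetric conjugate addition).
3. Enabling feature: C12 is flanked by the C13=C14 alkene, and C14 sits on quaternary C1. C14 can therefore carry the ring oxygen of a δ-lactone O–C20(=O)–C11–C10–C1–C14 bearing a (Z)-2-alkoxyvinyl arm. Its silyl ketene acetal is the allyl vinyl ether C12=C13–C14–O–C20=C11. C20 at the carboxyl level is the helper, reduced later to the C11 methyl.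
4. Forward order: δ-lactone template (C10, C1, C2) → opened and reclosed as the C14–O lactone → cyclohexene (key step) → C9–C6 chain with chlorohydrin → γ-lactone → ten-membered ring → esters.
5. Stereochemistry: C10 from Rh/(S)-BINAP; C1 and C2 from the lactone enolate aldol; C14 from Noyori reduction, relayed to C11 and C12 (with the (Z)-enol ether); C9 (and temporary C8) from the Evans auxiliary; C7/C6 from Felkin–Anh control and a chair allylchromium transition state; C8/C17 from tethered delivery; (Z)-C3=C4 from ring size.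

Key step: step 11

Remark: atoms are cited in every intermediate by the briarane numbering of the target (C1 quaternary; C2–C9 macro-ring; C10 ring-fusion CH; C11–C14 cyclohexene; C15 methyl on C1; C16 exocyclic methylene; C17–C19 lactone; C20 methyl on C11). The 2-bromopropanoyl unit is used as the racemate, because C17 is set only after enolate formation.

**Route**

Step 1
Reactants: 1 5,6-dihydro-2H-pyran-2-one; 2 (E)-2-phenylvinylboronic acid
Product: 3 (S)-4-styryl δ-lactone
Conditions: Rh(acac)(C2H4)2 (3 mol %), (S)-BINAP, dioxane/H2O 10:1, 100 °C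
Reagents that add atoms: none
Why: Hayashi–Miyaura rhodium-catalysed asymmetric 1,4-addition; the (S)-BINAP–rhodium alkenyl species adds to one face of the unsaturated lactone and sets C10, the styryl group being a masked C9 aldehyde.

Step 2
Reactants: 3 (S)-4-styryl δ-lactone
Product: 4 trans-3-methyl-4-styryl lactone
Conditions: LiN(iPr)2, THF, −78 °C; MeI, −78 → −40 °C
Reagents that add atoms: iodomethane CI
Why: lactone enolate alkylation; the C15 methyl enters anti to the C10 substituent (this centre is planarised again in step 4).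

Step 3
Reactants: 4 trans-3-methyl-4-styryl lactone
Product: 6 acetal lactone, via C9 aldehyde 5 (not isolated)
Conditions: O3, CH2Cl2, −78 °C; Me2S; then HC(OMe)3, PPTS (cat.), MeOH, 23 °C
Reagents that add atoms: ozone [O-][O+]=O; trimethyl orthoformate COC(OC)OC
Why: ozonolysis of the only alkene followed by acetalisation; the acetal stores C9 at the aldehyde level through the basic and hydride steps and blocks epimerisation at C10.

Step 4
Reactants: 6 acetal lactone; 7 acrolein
Product: 8 aldol lactone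
Conditions: LiN(iPr)2, THF, −78 °C; 7, −78 °C, 10 min; AcOH/THF quench at −78 °C
Reagents that add atoms: none
Why: aldol addition (1,2) of the tetrasubstituted lithium lactone enolate; the aldehyde adds anti to the C10 acetal (quaternary C1: C2 arm trans to C9, C15 cis), and a Zimmerman–Traxler chair with the ring-fixed enolate geometry (methyl cis to OLi) should place C2–OH syn to C15.

Step 5
Reactants: 8 aldol lactone
Product: 9 C2 silyl ether lactone
Conditions: TBSOTf, 2,6-lutidine, CH2Cl2, −78 → 0 °C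
Reagents that add atoms: tert-butyldimethylsilyl triflate CC(C)(C)[Si](C)(C)OS(=O)(=O)C(F)(F)F
Why: silylation of the hindered secondary alcohol protects C2–OH until the ring-closing metathesis and prevents retro-aldol cleavage.

Step 6
Reactants: 10 4-methoxybenzyl alcohol; 11 trichloroethylene
Product: 12 dichlorovinyl ether
Conditions: KH, THF, 0 °C; 11, −50 → 23 °C
Reagents that add atoms: none
Why: base-induced formation of dichloroacetylene and anti addition of the alkoxide (the standard dichlorovinyl ether entry to ynol ethers); gives the C13–C12–O unit with the C12 protecting group already in place.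

Step 7
Reactants: 9 C2 silyl ether lactone; 12 dichlorovinyl ether
Product: 14 hydroxy ynone, via lithium acetylide 13 (not isolated)
Conditions: 12, n-BuLi (2.2 equiv per 12), THF, −78 → −40 °C; then 9, −78 → −20 °C; NH4Cl (aq)
Reagents that add atoms: none
Why: elimination and chlorine–lithium exchange give the lithium alkoxyacetylide, which adds once to the lactone carbonyl (acetylide opening of a lactone; the lithium hemiketal resists a second addition); this forms C14–C13 and frees C20 as a primary alcohol.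

Step 8
Reactants: 14 hydroxy ynone
Product: 15 propargylic diol
Conditions: RuCl[(S,S)-TsDPEN](p-cymene) (5 mol %), iPrOH, 23 °C
Reagents that add atoms: none
Why: Noyori asymmetric transfer hydrogenation of an ynone; reagent control with the alkynyl group as the π-substituent should give (S) at C14, the centre that later steers the key step.

Step 9
Reactants: 15 propargylic diol
Product: 16 (Z)-enol ether diol
Conditions: H2 (1 atm), Pd/CaCO3 poisoned with Pb(OAc)2, quinoline, EtOAc, 23 °C
Reagents that add atoms: none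
Why: Lindlar semi-hydrogenation; syn addition of H2 to the ynol ether gives the (Z)-enol ether that later fixes C12, the monosubstituted C3 alkene reacting far more slowly.

Step 10
Reactants: 16 (Z)-enol ether diol
Product: 18 C14–O δ-lactone, via lactol 17 (not isolated)
Conditions: [Cu(MeCN)4]OTf (5 mol %), 2,2'-bipyridine, TEMPO, N-methylimidazole, air, MeCN, 23 °C
Reagents that add atoms: none
Why: copper/nitroxyl aerobic oxidative lactonisation of a 1,5-diol; only the primary C20 alcohol is oxidised, the aldehyde is trapped by C14–OH as the lactol and oxidised further, and the basic medium spares the acid-labile enol ether.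

Step 11
Reactants: 18 C14–O δ-lactone
Product: 21 cyclohexene acid, via silyl ketene acetal 19 (not isolated), via trimethylsilyl ester 20 (not isolated)
Conditions: Me3SiCl/Et3N (premixed), LiN(iPr)2, THF, −78 °C; then 23 → 60 °C; K2CO3, MeOH/H2O, then pH 5 buffer
Reagents that add atoms: chlorotrimethylsilane C[Si](C)(C)Cl (silicon stays only in 19 and 20)
Why: Kinetic enolisation of the δ-lactone in the presence of Me3SiCl gives the cyclic silyl ketene acetal 19, whose allyl vinyl ether array C12=C13–C14–O–C20=C11 undergoes a concerted [3,3]-sigmatropic (Ireland–Claisen) shift: C11–C12 forms as C14–O breaks, leaving the C13=C14 alkene and C20 as a silyl ester. The closest known reaction type is the Ireland–Claisen ring contraction of 6-alkenyl δ-lactones to cyclohexenecarboxylic acids, together with its dioxanone-to-dihydropyran variant. The cyclohexene (C1, C10, C11, C12, C13, C14) closes through a boat transition state shaped like a bicyclo[2.2.2]octane, the only geometry in which the vinyl arm on C14 can reach C11 across the lactone. C11 is controlled by C14: the vinyl arm lies on the lactone face syn to the C2 arm and anti to the C10 acetal, so C12 bonds on that face and C20 ends cis to C9 and C15. C12 is controlled by the enol ether geometry: in the boat the (Z)-alkoxy group points toward the C1–C10 bridge and ends trans to C20. The step needs enolisation at C11 without β-elimination or ionisation of the allylic C14–O bond; the internal Me3SiCl/Et3N quench at −78 °C and the absence of any other enolisable carbonyl secure this.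

Step 12
Reactants: 21 cyclohexene acid
Product: 22 C20 primary alcohol
Conditions: LiAlH4, THF, 0 → 23 °C
Reagents that add atoms: none
Why: hydride reduction of the carboxylic acid starts the removal of the helper oxidation level at C20; no other group is reducible.

Step 13
Reactants: 22 C20 primary alcohol
Product: 23 C20 mesylate
Conditions: MsCl, Et3N, CH2Cl2, 0 °C
Reagents that add atoms: methanesulfonyl chloride CS(=O)(=O)Cl
Why: sulfonylation activates the primary alcohol for hydride displacement.

Step 14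
Reactants: 23 C20 mesylate
Product: 24 C11-methyl acetal
Conditions: LiEt3BH, THF, 0 → 40 °C
Reagents that add atoms: none
Why: SN2 hydride displacement of the primary mesylate leaves the C20 methyl on C11 with the configuration set in step 11.

Step 15
Reactants: 24 C11-methyl acetal
Product: 25 C9 aldehyde
Conditions: PPTS, acetone/H2O 10:1, 45 °C
Reagents that add atoms: water O
Why: mild acetal hydrolysis frees the C9 aldehyde while silyl and benzyl-type ethers survive; the aldehyde is used at once to avoid epimerisation at C10.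

Step 16
Reactants: 26 3,4-dimethoxybenzyl alcohol; 27 bromoacetic acid
Product: 28 (3,4-dimethoxybenzyloxy)acetic acid
Conditions: NaH (2.2 equiv), THF, 0 → 60 °C; then HCl (aq)
Reagents that add atoms: none
Why: Williamson etherification gives the glycolic acid carrying the oxidatively removable C8 protecting group.

Step 17
Reactants: 28 (3,4-dimethoxybenzyloxy)acetic acid; 29 (R)-4-benzyloxazolidin-2-one
Product: 31 glycolate imide, via mixed anhydride 30 (not isolated)
Conditions: t-BuCOCl, Et3N, THF, −20 °C; then 29, LiCl, 23 °C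
Reagents that add atoms: pivaloyl chloride CC(C)(C)C(=O)Cl (retained only in 30)
Why: N-acylation of the oxazolidinone through the mixed pivalic anhydride, a standard preparation of Evans imides.

Step 18
Reactants: 25 C9 aldehyde; 31 glycolate imide
Product: 33 syn-glycolate aldol adduct, via boron enolate 32 (not isolated)
Conditions: 31, Bu2BOTf, Et3N, CH2Cl2, −78 → 0 °C; then 25, −78 → 0 °C; pH 7 buffer, MeOH
Reagents that add atoms: dibutylboron triflate CCCCB(CCCC)OS(=O)(=O)C(F)(F)F (boron stays only in 32)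
Why: Evans syn-glycolate aldol through the (Z)-boron enolate and a Zimmerman–Traxler chair; the (R)-auxiliary fixes C9 and the temporary C8 centre, and the required anti-Felkin sense at C9 is the one a (Z)-enolate prefers with this α-branched aldehyde.

Step 19
Reactants: 33 syn-glycolate aldol adduct
Product: 34 C9 silyl ether imide
Conditions: TBSOTf, 2,6-lutidine, CH2Cl2, −78 → 0 °C
Reagents that add atoms: tert-butyldimethylsilyl triflate CC(C)(C)[Si](C)(C)OS(=O)(=O)C(F)(F)F
Why: silylation masks C9–OH, which must not be oxidised or acylated before the final acetylation.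

Step 20
Reactants: 34 C9 silyl ether imide
Product: 35 C7 primary alcohol
Conditions: LiBH4, MeOH (1 equiv), THF, 0 °C
Reagents that add atoms: none
Why: reductive cleavage of the N-acyl oxazolidinone at the exocyclic carbonyl; the auxiliary is recovered.

Step 21
Reactants: 35 C7 primary alcohol
Product: 36 C7 aldehyde
Conditions: Dess–Martin periodinane, NaHCO3, CH2Cl2, 0 → 23 °C
Reagents that add atoms: none
Why: buffered Dess–Martin oxidation gives the α-alkoxy aldehyde without epimerising C8, whose configuration directs the next step.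

Step 22
Reactants: 37 1,3-dichloroacetone; 38 vinylmagnesium bromide
Product: 39 bis(chloromethyl) vinyl carbinol
Conditions: THF, −78 °C; NH4Cl (aq)
Reagents that add atoms: none
Why: Grignard 1,2-addition to the ketone assembles C16, C5, C6 and the C4 vinyl group in one piece.

Step 23
Reactants: 39 bis(chloromethyl) vinyl carbinol
Product: 40 dichlorodiene
Conditions: Burgess reagent (methyl N-(triethylammoniosulfonyl)carbamate), benzene, 50 °C; used at once, with BHT
Reagents that add atoms: none
Why: Burgess dehydration (syn elimination through the sulfamate ester toward a chloromethyl hydrogen) gives the conjugated 2-vinyl-1,3-dichloropropene; its alkene geometry is irrelevant because the derived allylchromium equilibrates.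

Step 24
Reactants: 36 C7 aldehyde; 40 dichlorodiene
Product: 42 anti-chlorohydrin, via allylchromium 41 (not isolated)
Conditions: CrCl2 (5 equiv), THF, 0 → 23 °C
Reagents that add atoms: chromium dichloride Cl[Cr]Cl (chromium only in 41)
Why: Nozaki–Hiyama-type γ-chloroallylation; the allylic C–Cl bond inserts chromium and the γ-carbon (C6, bearing Cl) adds through a chair transition state to give the anti C6–Cl/C7–OH pair with the C5=C16 methylene, while Felkin–Anh addition anti to the C8 ether oxygen sets C7.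

Step 25
Reactants: 42 anti-chlorohydrin; 43 2-bromopropanoyl bromide
Product: 44 C7 2-bromopropanoate
Conditions: pyridine, CH2Cl2, −20 → 0 °C
Reagents that add atoms: none
Why: acylation of the only free hydroxyl installs C17–C19 as the Reformatsky donor on O7.

Step 26
Reactants: 44 C7 2-bromopropanoate
Product: 45 C8 alcohol
Conditions: DDQ (1.2 equiv), CH2Cl2/pH 7 buffer 10:1, 0 °C
Reagents that add atoms: none
Why: oxidative debenzylation; the more electron-rich 3,4-dimethoxybenzyl ether should be cleaved by DDQ well before the 4-methoxybenzyl ether at C12.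

Step 27
Reactants: 45 C8 alcohol
Product: 46 C8 ketone
Conditions: Dess–Martin periodinane, NaHCO3, CH2Cl2, 0 → 23 °C
Reagents that add atoms: none
Why: neutral oxidation of the secondary alcohol gives the ketone acceptor without base that could eliminate the C6 chloride.

Step 28
Reactants: 46 C8 ketone
Product: 48 γ-lactone, via samarium enolate 47 (not isolated)
Conditions: SmI2 (2.2 equiv), THF, −78 °C; NH4Cl (aq)
Reagents that add atoms: samarium diiodide I[Sm]I (samarium only in 47)
Why: SmI2-mediated intramolecular Reformatsky reaction (5-exo aldol closure); the enolate tethered through O7 attacks the C8 ketone in the rotamer that keeps the C9 branch anti to C6 (C8–OH cis to C6), and the C18 methyl settles trans to the C9 branch, which is also the thermodynamic arrangement at epimerisable C17.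

Step 29
Reactants: 48 γ-lactone
Product: 49 seco triol
Conditions: HF·pyridine, pyridine, THF, 0 → 23 °C
Reagents that add atoms: none
Why: fluoride-mediated desilylation frees C2–OH and C9–OH under mildly acidic conditions that should not trigger translactonisation; the free allylic hydroxyl also makes the C3 alkene a better metathesis partner.

Step 30
Reactants: 49 seco triol
Product: 50 ten-membered diene triol
Conditions: second-generation Grubbs catalyst RuCl2(PCy3)(H2IMes)(=CHPh) (10 mol %), CH2Cl2 (1 mM), 40 °C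
Reagents that add atoms: none
Why: ring-closing metathesis between the C3 vinyl group and the terminal vinyl of the 2-substituted diene closes the ten-membered ring with loss of ethene; the ring size enforces the (Z)-C3=C4 geometry and the 1,1-disubstituted C5=C16 alkene is the less reactive site.

Step 31
Reactants: 50 ten-membered diene triol
Product: 51 C2,C9-diacetate
Conditions: Ac2O, DMAP, pyridine, 23 °C
Reagents that add atoms: acetic anhydride CC(=O)OC(C)=O
Why: DMAP-catalysed acetylation of the two secondary alcohols; the tertiary C8–OH does not react.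

Step 32
Reactants: 51 C2,C9-diacetate
Product: 52 C12 alcohol
Conditions: DDQ, CH2Cl2/pH 7 buffer 10:1, 0 → 23 °C
Reagents that add atoms: none
Why: oxidative cleavage of the 4-methoxybenzyl ether under neutral conditions frees C12–OH without touching the esters, the allylic chloride or the diene.

Step 33
Reactants: 52 C12 alcohol
Product: 53 CNP0305105.1
Conditions: (EtCO)2O, DMAP, Et3N, CH2Cl2, 0 °C
Reagents that add atoms: propionic anhydride CCC(=O)OC(=O)CC
Why: acylation of the only reactive hydroxyl installs the C12 propionate and completes the target.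

**Compound list**

1 | 5,6-dihydro-2H-pyran-2-one | O=C1C=CCCO1 | starting material
2 | (E)-2-phenylvinylboronic acid | OB(O)/C=C/c1ccccc1 | starting material
3 | (S)-4-[(E)-2-phenylvinyl]tetrahydro-2H-pyran-2-one (carbonyl = C14, stereocentre = C10) | O=C1C[C@@H](/C=C/c2ccccc2)CCO1 | intermediate
4 | (3R,4R)-3-methyl-4-[(E)-2-phenylvinyl]tetrahydro-2H-pyran-2-one (methyl trans to styryl) | C[C@@H]1[C@@H](/C=C/c2ccccc2)CCOC1=O | intermediate
5 | (3R,4S)-3-methyl-2-oxotetrahydro-2H-pyran-4-carbaldehyde | C[C@@H]1[C@@H](C=O)CCOC1=O | intermediate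
6 | (3R,4S)-4-(dimethoxymethyl)-3-methyltetrahydro-2H-pyran-2-one | C[C@@H]1[C@@H](C(OC)OC)CCOC1=O | intermediate
7 | acrolein | C=CC=O | starting material
8 | aldol lactone: 4-(dimethoxymethyl)-3-(1-hydroxyprop-2-enyl)-3-methyltetrahydropyran-2-one, hydroxyallyl arm trans to the acetal, C2–OH syn to C15 | C=C[C@H](O)[C@]1(C)[C@@H](C(OC)OC)CCOC1=O | intermediate
9 | C2 tert-butyldimethylsilyl ether of 8 | C=C[C@H](O[Si](C)(C)C(C)(C)C)[C@]1(C)[C@@H](C(OC)OC)CCOC1=O | intermediate
10 | 4-methoxybenzyl alcohol | COc1ccc(CO)cc1 | starting material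
11 | trichloroethylene | ClC=C(Cl)Cl | starting material
12 | 1-{[(E)-1,2-dichlorovinyl]oxymethyl}-4-methoxybenzene | COc1ccc(CO/C(Cl)=C\Cl)cc1 | intermediate
13 | lithium [(4-methoxybenzyl)oxy]acetylide | [Li]C#COCc1ccc(OC)cc1 | intermediate
14 | hydroxy ynone: open chain with C14 ketone bearing the alkoxyethynyl group, C20 primary alcohol, C9 acetal, C2 silyl ether | C=C[C@H](O[Si](C)(C)C(C)(C)C)[C@@](C)(C(=O)C#COCc1ccc(OC)cc1)[C@@H](C(OC)OC)CCO | intermediate
15 | (14S)-propargylic diol from 14 | C=C[C@H](O[Si](C)(C)C(C)(C)C)[C@@](C)([C@H](O)C#COCc1ccc(OC)cc1)[C@@H](C(OC)OC)CCO | intermediate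
16 | (Z)-enol ether diol (C12=C13 cis, 4-methoxybenzyloxy on C12) | C=C[C@H](O[Si](C)(C)C(C)(C)C)[C@@](C)([C@H](O)/C=C\OCc1ccc(OC)cc1)[C@@H](C(OC)OC)CCO | intermediate
17 | lactol (C20 hemiacetal closed on O14) | C=C[C@H](O[Si](C)(C)C(C)(C)C)[C@@]1(C)[C@@H](/C=C\OCc2ccc(OC)cc2)OC(O)C[C@@H]1C(OC)OC | intermediate
18 | δ-lactone O14–C20(=O)–C11–C10–C1–C14 with the (Z)-2-(4-methoxybenzyloxy)vinyl arm on C14 cis to the C2 arm | C=C[C@H](O[Si](C)(C)C(C)(C)C)[C@@]1(C)[C@@H](/C=C\OCc2ccc(OC)cc2)OC(=O)C[C@@H]1C(OC)OC | intermediate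
19 | cyclic trimethylsilyl ketene acetal of 18 (C20=C11) | C=C[C@H](O[Si](C)(C)C(C)(C)C)[C@@]1(C)[C@@H](/C=C\OCc2ccc(OC)cc2)OC(O[Si](C)(C)C)=C[C@@H]1C(OC)OC | intermediate
20 | trimethylsilyl ester of 21 | C=C[C@H](O[Si](C)(C)C(C)(C)C)[C@@]1(C)C=C[C@@H](OCc2ccc(OC)cc2)[C@H](C(=O)O[Si](C)(C)C)[C@@H]1C(OC)OC | intermediate
21 | cyclohexene acid: C13=C14 ring alkene, C12 4-methoxybenzyl ether, C11 carboxyl (C20) cis to the C10 acetal and C15, trans to O12 | C=C[C@H](O[Si](C)(C)C(C)(C)C)[C@@]1(C)C=C[C@@H](OCc2ccc(OC)cc2)[C@H](C(=O)O)[C@@H]1C(OC)OC | intermediate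
22 | C20 primary alcohol | C=C[C@H](O[Si](C)(C)C(C)(C)C)[C@@]1(C)C=C[C@@H](OCc2ccc(OC)cc2)[C@H](CO)[C@@H]1C(OC)OC | intermediate
23 | C20 methanesulfonate | C=C[C@H](O[Si](C)(C)C(C)(C)C)[C@@]1(C)C=C[C@@H](OCc2ccc(OC)cc2)[C@H](COS(C)(=O)=O)[C@@H]1C(OC)OC | intermediate
24 | C11-methyl cyclohexene with C9 dimethyl acetal | C=C[C@H](O[Si](C)(C)C(C)(C)C)[C@@]1(C)C=C[C@@H](OCc2ccc(OC)cc2)[C@H](C)[C@@H]1C(OC)OC | intermediate
25 | C9 aldehyde of the cyclohexene core | C=C[C@H](O[Si](C)(C)C(C)(C)C)[C@@]1(C)C=C[C@@H](OCc2ccc(OC)cc2)[C@H](C)[C@@H]1C=O | intermediate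
26 | 3,4-dimethoxybenzyl alcohol | COc1ccc(CO)cc1OC | starting material
27 | bromoacetic acid | OC(=O)CBr | starting material
28 | 2-[(3,4-dimethoxybenzyl)oxy]acetic acid | COc1ccc(COCC(=O)O)cc1OC | intermediate
29 | (R)-4-benzyloxazolidin-2-one | O=C1N[C@H](Cc2ccccc2)CO1 | starting material
30 | mixed anhydride of 28 with pivalic acid | COc1ccc(COCC(=O)OC(=O)C(C)(C)C)cc1OC | intermediate
31 | (R)-4-benzyl-3-{2-[(3,4-dimethoxybenzyl)oxy]acetyl}oxazolidin-2-one | COc1ccc(COCC(=O)N2C(=O)OC[C@H]2Cc2ccccc2)cc1OC | intermediate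
32 | (Z)-dibutylboron enolate of 31 | COc1ccc(CO/C=C(\OB(CCCC)CCCC)N2C(=O)OC[C@H]2Cc2ccccc2)cc1OC | intermediate
33 | syn-glycolate aldol adduct: C9–OH and C8 3,4-dimethoxybenzyl ether syn, C7 imide | C=C[C@H](O[Si](C)(C)C(C)(C)C)[C@@]1(C)C=C[C@@H](OCc2ccc(OC)cc2)[C@H](C)[C@@H]1[C@H](O)[C@@H](OCc1ccc(OC)c(OC)c1)C(=O)N1C(=O)OC[C@H]1Cc1ccccc1 | intermediate
34 | C9 tert-butyldimethylsilyl ether of 33 | C=C[C@H](O[Si](C)(C)C(C)(C)C)[C@@]1(C)C=C[C@@H](OCc2ccc(OC)cc2)[C@H](C)[C@@H]1[C@H](O[Si](C)(C)C(C)(C)C)[C@@H](OCc1ccc(OC)c(OC)c1)C(=O)N1C(=O)OC[C@H]1Cc1ccccc1 | intermediate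
35 | C7 primary alcohol | C=C[C@H](O[Si](C)(C)C(C)(C)C)[C@@]1(C)C=C[C@@H](OCc2ccc(OC)cc2)[C@H](C)[C@@H]1[C@H](O[Si](C)(C)C(C)(C)C)[C@@H](OCc1ccc(OC)c(OC)c1)CO | intermediate
36 | C7 aldehyde | C=C[C@H](O[Si](C)(C)C(C)(C)C)[C@@]1(C)C=C[C@@H](OCc2ccc(OC)cc2)[C@H](C)[C@@H]1[C@H](O[Si](C)(C)C(C)(C)C)[C@@H](OCc1ccc(OC)c(OC)c1)C=O | intermediate
37 | 1,3-dichloroacetone | ClCC(=O)CCl | starting material
38 | vinylmagnesium bromide | C=C[Mg]Br | starting material
39 | 1-chloro-2-(chloromethyl)but-3-en-2-ol | ClCC(O)(CCl)C=C | intermediate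
40 | 1-chloro-2-(chloromethyl)buta-1,3-diene (E/Z mixture) | ClCC(C=C)=CCl | intermediate
41 | [2-(chloromethylidene)but-3-enyl]chromium dichloride | Cl[Cr](Cl)CC(C=C)=CCl | intermediate
42 | anti-chlorohydrin: C7–OH, C6–Cl, C5=C16 methylene, C4 vinyl; C8 ether and C9 silyl ether retained | C=C[C@H](O[Si](C)(C)C(C)(C)C)[C@@]1(C)C=C[C@@H](OCc2ccc(OC)cc2)[C@H](C)[C@@H]1[C@H](O[Si](C)(C)C(C)(C)C)[C@@H](OCc1ccc(OC)c(OC)c1)[C@@H](O)[C@@H](Cl)C(=C)C=C | intermediate
43 | 2-bromopropanoyl bromide (racemic) | CC(Br)C(=O)Br | starting material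
44 | C7 2-bromopropanoate (epimers at CHBr) | C=C[C@H](O[Si](C)(C)C(C)(C)C)[C@@]1(C)C=C[C@@H](OCc2ccc(OC)cc2)[C@H](C)[C@@H]1[C@H](O[Si](C)(C)C(C)(C)C)[C@@H](OCc1ccc(OC)c(OC)c1)[C@@H](OC(=O)C(C)Br)[C@@H](Cl)C(=C)C=C | intermediate
45 | C8 alcohol | C=C[C@H](O[Si](C)(C)C(C)(C)C)[C@@]1(C)C=C[C@@H](OCc2ccc(OC)cc2)[C@H](C)[C@@H]1[C@H](O[Si](C)(C)C(C)(C)C)[C@@H](O)[C@@H](OC(=O)C(C)Br)[C@@H](Cl)C(=C)C=C | intermediate
46 | C8 ketone with C7 2-bromopropanoate | C=C[C@H](O[Si](C)(C)C(C)(C)C)[C@@]1(C)C=C[C@@H](OCc2ccc(OC)cc2)[C@H](C)[C@@H]1[C@H](O[Si](C)(C)C(C)(C)C)C(=O)[C@@H](OC(=O)C(C)Br)[C@@H](Cl)C(=C)C=C | intermediate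
47 | samarium ester enolate of 46 | C=C[C@H](O[Si](C)(C)C(C)(C)C)[C@@]1(C)C=C[C@@H](OCc2ccc(OC)cc2)[C@H](C)[C@@H]1[C@H](O[Si](C)(C)C(C)(C)C)C(=O)[C@@H](OC(O[Sm](I)I)=CC)[C@@H](Cl)C(=C)C=C | intermediate
48 | γ-lactone (C7–O, C8–OH, C17 methyl) with C2 and C9 silyl ethers, open ten-membered ring | C=C[C@H](O[Si](C)(C)C(C)(C)C)[C@@]1(C)C=C[C@@H](OCc2ccc(OC)cc2)[C@H](C)[C@@H]1[C@H](O[Si](C)(C)C(C)(C)C)[C@]2(O)[C@@H](C)C(=O)O[C@H]2[C@@H](Cl)C(=C)C=C | intermediate
49 | seco triol (C2–OH, C8–OH, C9–OH) | C=C[C@H](O)[C@@]1(C)C=C[C@@H](OCc2ccc(OC)cc2)[C@H](C)[C@@H]1[C@H](O)[C@]2(O)[C@@H](C)C(=O)O[C@H]2[C@@H](Cl)C(=C)C=C | intermediate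
50 | ten-membered (Z)-diene triol with C12 4-methoxybenzyl ether | C=C1/C=C\[C@H](O)[C@@]2(C)C=C[C@@H](OCc3ccc(OC)cc3)[C@H](C)[C@@H]2[C@H](O)[C@]2(O)[C@@H](C)C(=O)O[C@H]2[C@H]1Cl | intermediate
51 | C2,C9-diacetate | C=C1/C=C\[C@H](OC(C)=O)[C@@]2(C)C=C[C@@H](OCc3ccc(OC)cc3)[C@H](C)[C@@H]2[C@H](OC(C)=O)[C@]2(O)[C@@H](C)C(=O)O[C@H]2[C@H]1Cl | intermediate
52 | C12 alcohol | C=C1/C=C\[C@H](OC(C)=O)[C@@]2(C)C=C[C@@H](O)[C@H](C)[C@@H]2[C@H](OC(C)=O)[C@]2(O)[C@@H](C)C(=O)O[C@H]2[C@H]1Cl | intermediate
53 | CNP0305105.1 | C=C1/C=C\[C@H](OC(C)=O)[C@@]2(C)C=C[C@@H](OC(=O)CC)[C@H](C)[C@@H]2[C@H](OC(C)=O)[C@]2(O)[C@@H](C)C(=O)O[C@H]2[C@H]1Cl | target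

**Step count and risks**

Total step count: 33. Longest linear sequence: 28 steps (steps 1–5, 7–15, 18–21, 24–33).

Steps most likely to fail:

1. Step 30 (ring-closing metathesis). The process at risk is slow catalyst loading on the hindered allylic-carbinol alkene and a sluggish vinylcarbene on the diene, so that oligomerisation outruns ten-membered ring closure. Fallback, setting out from 49 and returning at 50: MnO2 in CH2Cl2 should oxidise only the allylic C2–OH to the C2 vinyl ketone F3. Metathesis of this flatter enone, with the same ruthenium catalyst class, should give the macrocyclic C2 ketone F4. Luche reduction (NaBH4, CeCl3·7H2O, MeOH, −78 °C), with hydride expected from the face away from the C15 methyl, then returns 50. This detour also gives a second chance to set C2.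

2. Step 24 (γ-chloroallylation). The processes at risk are loss of γ-regioselectivity of the allylchromium, erosion of the anti and Felkin–Anh selectivities, and polymerisation of diene 40. Fallback, setting out from 36 and returning at 42: 2-(bromomethyl)buta-1,3-diene and dimethyl sulfide give the sulfonium salt F1. Its ylide (KN(SiMe3)2, THF, −78 °C) adds to 36 in a Corey–Chaykovsky epoxidation to give the trans-vinyl epoxide F2, again with Felkin–Anh control at C7. Opening of F2 by chloride at the allylic C6 with inversion (Li2CuCl4, THF) then gives 42.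

3. Step 28 (SmI2 Reformatsky). The processes at risk are reductive cleavage of the α-oxygenated ketone (loss of the C7 acyloxy or C9 silyloxy group) and β-elimination of chloride, both competing with the aldol closure. Fallback, setting out from 42 and returning at 48: the C7 hydroxyl is silylated (Et3SiOTf, 2,6-lutidine) to the C7 triethylsilyl ether F5. DDQ gives the C8 alcohol F6, and Dess–Martin oxidation gives the C8 ketone F7. Brief HF·pyridine treatment removes only the triethylsilyl group and gives the α-hydroxy ketone F8. The lithium enolate of ethyl propionate (2.5 equiv, MgBr2·OEt2, THF, −78 °C) then adds under chelation control between O7 and the ketone, anti to C6, to give the open aldol ester F9. F9 lactonises onto O7 to 48; C17 can be equilibrated with DBU if needed.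

Further compounds
F1 | step 24 | dimethyl(2-methylidenebut-3-en-1-yl)sulfonium bromide | C[S+](C)CC(=C)C=C.[Br-]
F2 | step 24 | trans-C6–C7 vinyl epoxide of the side chain (C7 as in 42, C6 inverted relative to 42) | C=C[C@H](O[Si](C)(C)C(C)(C)C)[C@@]1(C)C=C[C@@H](OCc2ccc(OC)cc2)[C@H](C)[C@@H]1[C@H](O[Si](C)(C)C(C)(C)C)[C@@H](OCc1ccc(OC)c(OC)c1)[C@H]1O[C@@H]1C(=C)C=C
F3 | step 30 | C2 vinyl ketone of 49 | C=CC(=O)[C@@]1(C)C=C[C@@H](OCc2ccc(OC)cc2)[C@H](C)[C@@H]1[C@H](O)[C@]2(O)[C@@H](C)C(=O)O[C@H]2[C@@H](Cl)C(=C)C=C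
F4 | step 30 | macrocyclic C2 ketone (2-oxo analogue of 50) | C=C1/C=C\C(=O)[C@@]2(C)C=C[C@@H](OCc3ccc(OC)cc3)[C@H](C)[C@@H]2[C@H](O)[C@]2(O)[C@@H](C)C(=O)O[C@H]2[C@H]1Cl
F5 | step 28 | C7 triethylsilyl ether of 42 | C=C[C@H](O[Si](C)(C)C(C)(C)C)[C@@]1(C)C=C[C@@H](OCc2ccc(OC)cc2)[C@H](C)[C@@H]1[C@H](O[Si](C)(C)C(C)(C)C)[C@@H](OCc1ccc(OC)c(OC)c1)[C@@H](O[Si](CC)(CC)CC)[C@@H](Cl)C(=C)C=C
F6 | step 28 | C8 alcohol with C7 triethylsilyl ether | C=C[C@H](O[Si](C)(C)C(C)(C)C)[C@@]1(C)C=C[C@@H](OCc2ccc(OC)cc2)[C@H](C)[C@@H]1[C@H](O[Si](C)(C)C(C)(C)C)[C@@H](O)[C@@H](O[Si](CC)(CC)CC)[C@@H](Cl)C(=C)C=C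
F7 | step 28 | C8 ketone with C7 triethylsilyl ether | C=C[C@H](O[Si](C)(C)C(C)(C)C)[C@@]1(C)C=C[C@@H](OCc2ccc(OC)cc2)[C@H](C)[C@@H]1[C@H](O[Si](C)(C)C(C)(C)C)C(=O)[C@@H](O[Si](CC)(CC)CC)[C@@H](Cl)C(=C)C=C
F8 | step 28 | C7-hydroxy C8 ketone | C=C[C@H](O[Si](C)(C)C(C)(C)C)[C@@]1(C)C=C[C@@H](OCc2ccc(OC)cc2)[C@H](C)[C@@H]1[C@H](O[Si](C)(C)C(C)(C)C)C(=O)[C@@H](O)[C@@H](Cl)C(=C)C=C
F9 | step 28 | open aldol ethyl ester (seco form of 48) | C=C[C@H](O[Si](C)(C)C(C)(C)C)[C@@]1(C)C=C[C@@H](OCc2ccc(OC)cc2)[C@H](C)[C@@H]1[C@H](O[Si](C)(C)C(C)(C)C)[C@](O)([C@@H](C)C(=O)OCC)[C@@H](O)[C@@H](Cl)C(=C)C=C
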